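## Analysis of the target

Compound 30 is a C30 apo-carotenoid, (3R)-3-hydroxy-7,8-didehydro-8'-apo-β-caroten-8'-al (carotenoid numbering is used throughout). Its single ring is a cyclohexene C1–C6 with a gem-dimethyl group on C1, a methyl group on C5 and a tetrasubstituted C5=C6 bond, and C6 carries the C7≡C8 triple bond. From C9 to C9' runs an all-E heptaene with methyl groups on C9, C13, C13' and C9', ending in the C8' aldehyde. The only stereocentre is C3 (R), a secondary carbinol homoallylic to the ring alkene; the rest of the stereochemical content is seven alkene geometries. The polyenal is sensitive to light, oxygen, acid and base. The C9=C10 bond lies next to the sterically small triple bond and has little thermodynamic preference for E, so iodine or light cannot be used to repair geometry at any stage. The hard points are the bond from the fully substituted ring carbon C6 to the alkyne, the control of seven geometries, and the union of two long unsaturated pieces. The strategy rests on the central disubstituted C15=C15' bond. Cutting it gives a C20 enyne half (C1–C15) and a C10 half (C15'–C8') in which C15 and C15' can both be allylic CH2 groups bridged by sulfur. The C10 half has its methyl groups on C13' and C9', a 2,6-relationship on the eight-carbon chain, so the symmetrical 2,7-dimethylocta-2,4,6-trienedial cannot supply it and the half is assembled from two C5 units.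

## Retrosynthetic reasoning

**30 ⇒ 28 (through 29).** The last operation removes protecting groups only. The C8' aldehyde cannot be free while carbanions are generated beside a sulfone, and the C3 hydroxyl must be masked from the enolisation of step 4 onward, so 30 is traced back to the silyl ether acetal 28. Fluoride frees the hydroxyl (29) while the aldehyde is still an acetal, and dilute aqueous acid in the same flask then opens the acetal. No carbon–carbon bond is made after 28.

**28 ⇒ 24.** The C15=C15' bond is cut and replaced by a sulfonyl bridge between two CH2 groups. This is the only place where both flanking carbons are unhindered allylic methylenes, so both are doubly acidified in sulfone 24 and either can start the extrusion sequence (25, then 26). The cut gives halves of manageable size. It also places the one geometry that is not fixed beforehand at the centre of the polyene, where a Z isomer (27) is corrected most easily by heat. The forward reaction must form one alkene and touch nothing else.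

**24 ⇒ 23 ⇒ 21 + 20.** The two C–S bonds are cut next. The sulfone comes from sulfide 23 by a sulfur-selective, neutral oxidation. The sulfide comes from an SN2 reaction at sp3 carbon between the thiolate of 22 (released from thioacetate 20) and the allylic bromide 21. The bromide is placed on the C20 half because its alcohol precursor 11 is one step away. The C10 half carries the sulfur because its alcohol 19 takes sulfur by a Mitsunobu reaction without an ionisable halide.

**21 ⇒ 11 ⇒ 10 ⇒ 8 + 9.** The C11=C12 bond is cut by a Horner–Wadsworth–Emmons disconnection. Phosphonate 9 brings C12–C15 with the C13=C14 bond already in place and C15 at the ester level; reduction and bromination give 21. The cut is made here because an enal (8) and a stabilised allylic phosphonate reliably give an E disubstituted alkene.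

**8 ⇒ 7 ⇒ 5 + 6.** The C6–C7 bond is cut between an sp2 and an sp carbon. Enynol 6 supplies the triple bond and the critical 9E alkene ready-made, so neither has to be created next to the hindered ring. The forward reaction is an alkynylation of enol triflate 5 and must overcome the two substituents flanking C6.

**5 ⇒ 4 ⇒ 3 ⇒ 2 ⇒ 1.** The ring comes from 1. An enzymatic conjugate reduction sets a first centre (C6 of 2). It relays to the carbinol centre of 3 in a diastereoselective carbonyl reduction. The relay centre is then erased when the only enolisable position of 4 is converted into the enol triflate. This fixes the position of the ring alkene without ambiguity and leaves one stereocentre, the future C3.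

**20 ⇒ 19 ⇒ 18 ⇒ 16 + 17.** In the C10 half the C11'=C12' bond is cut, again as a Horner–Wadsworth–Emmons step. Aldehyde 17 supplies C12'–C15' with the E C13'=C14' bond and the C15' oxygen. Phosphonate 16 supplies C11'–C8' with the aldehyde already masked. Deacetylation and thioacetate formation follow.

**16 ⇒ 15 ⇒ 14 ⇒ 12 + 13.** The phosphonate is cut at C–P (Arbuzov) and then at C9'–C10'. Addition of the vinyl nucleophile 13 to ketone 12 gives carbinol 14, and bromination with allylic transposition moves the functional group to the chain end in 15.

## Alternatives that were turned down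

**Alternative 1: ring closure by cation–olefin cyclisation.** The ring bond C1–C6 is cut, so the ring would come from the acyclic tertiary alcohol A1, which already carries the C3 silyloxy centre and a silylated enyne. In the forward step a strong Brønsted acid in a fluorinated alcohol, or a Lewis acid, ionises the C1 alcohol, C6 of the enyne alkene attacks the cation in a 6-endo closure, and loss of the C6 proton gives the ring enyne A2.

- For: the C3 centre would come from open-chain asymmetric synthesis without a relay centre or a diastereomer separation, and the alkyne is on C6 before the ring exists, so no metal coupling at a hindered carbon is needed. On these two points it is at least as good as the chosen route.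
- Against: the nucleophile is an alkene deactivated by conjugation with the alkyne, and it must react through the carbon that bears the alkyne. The C5 cation can lose a proton toward C4 or C18 as well as from C6, and the C4-ene isomer makes the C3 silyloxy group allylic and ionisable under the same acid, which would destroy the only stereocentre. The C1 cation can also simply eliminate.
- Comparison: A2 is only the C11 ring piece, so the whole C9–C8' chain would still need several more bond-forming stages. The chosen route reaches triflate 5 in four steps with the alkene position fixed by construction, and puts its risk into one late step instead of an early one that everything depends on.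

**Alternative 2: carbometalation of a ring diyne and cross-coupling.** The bonds C9–C19 and C10–C11 are cut. The forward step is a zirconocene-catalysed syn-methylalumination of the terminal alkyne of ring 1,3-diyne A3, followed in the same pot by transmetalation to zinc and palladium-catalysed Negishi coupling with hexaenyl iodide A4 to give bis-silyl ether A5. Desilylation and allylic oxidation would then lead to 30.

- For: the C9=C10 geometry is set as E by the syn-addition mechanism, and this is the alkene that cannot be corrected by equilibration. The coupling is stereospecific, late and highly convergent. In geometric control this alternative is stronger than the chosen route, which depends on the selectivity of an olefination at C13=C14 and on thermal correction at C15=C15'.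
- Against: a conjugated diyne offers the metal two alkynes and an acidic terminal C–H, so regio- and chemoselectivity of the carbometalation are not assured. A4 contains six alkenes, three of them trisubstituted, and would need a long geometry-controlled sequence of its own while being light-sensitive as a polyenyl iodide. Two more steps follow the coupling.
- Comparison: the chosen route builds both halves by short condensation sequences from C5 and C6 units, buys the 9E alkene in 6, and joins the halves at sp3 carbon without an organometallic reagent.

**Alternative 3: ring sulfone plus C20 dialdehyde, alkyne by double elimination.** The C7–C8 bond is cut, with the triple bond made from it. The lithiated ring sulfone A6 adds through C7 to the free aldehyde of A8, the mono-dimethyl acetal of the symmetrical C20 dialdehyde A7. O-Phosphorylation and excess alkoxide base then eliminate phosphate and sulfinate in one pot to give A9, which is the same compound as 28.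

- For: it is the shortest and most convergent plan. The complete all-E polyene is bought in A7, so no chain geometry has to be made. On step economy and chain geometry it is clearly stronger than the chosen route.
- Against: A8 requires a statistical mono-protection of A7, and A6 needs a one-carbon homologation at the hindered ring carbon. The carbanion of A6 is flanked by the tetrasubstituted C6 and adds reversibly to an α-methyl enal. In the second elimination the base must remove the vinylic C8 hydrogen while allylic hydrogens on C4 and C18 are also within reach, and 1,4-elimination through these would give an allenic C6=C7=C8 end group instead of the alkyne.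
- Comparison: the chosen route takes the triple bond from 6 and forms C6–C7 by a palladium coupling, so no strong-base elimination creates the alkyne. Its risky step acts on two unhindered CH2 groups, and all its intermediates are differentiated by construction.

Key step: step 18

Assumption: (E)-4-acetoxy-2-methylbut-2-enal 17, the C5 aldehyde of industrial vitamin A acetate manufacture, is taken as purchasable, as is isomerically pure 6.
Assumption: carbanions, enolates, alkoxides and thiolates made by deprotonating a numbered compound are treated as forms of that compound and carry no number of their own.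

## Route

Step 1
Reactants: 1 ketoisophorone (2,6,6-trimethylcyclohex-2-ene-1,4-dione)
Product: 2 (6R)-2,2,6-trimethylcyclohexane-1,4-dione
Conditions: ene-reductase (old yellow enzyme 2 of Saccharomyces cerevisiae), NADP+ (cat.), D-glucose, glucose dehydrogenase, KH2PO4/K2HPO4 buffer pH 7, 30 °C
Reagents that add atoms: none
Why: Enzymatic conjugate reduction of the doubly activated C=C bond by a flavin-dependent ene-reductase; hydride and proton are delivered to fixed faces in the active site, which sets the 6R centre. The pH is kept neutral and the time short because this centre is α to a ketone and its purity is relayed to C3 of the target in step 2.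

Step 2
Reactants: 2 (6R)-2,2,6-trimethylcyclohexane-1,4-dione
Product: 3 (4R,6R)-4-hydroxy-2,2,6-trimethylcyclohexan-1-one
Conditions: H2 (10 bar), Raney Ni, MeOH, rt; recrystallisation from i-Pr2O/hexane
Reagents that add atoms: none
Why: Chemoselective heterogeneous hydrogenation of the less hindered C4 carbonyl (C1 lies between CMe2 and CHMe); hydrogen is delivered to the face away from the axial C2 methyl group, so the 6R centre is relayed into 4R with the hydroxyl trans to the 6-methyl group. The 4S diastereomer must be removed here by crystallisation, because step 4 erases C6 and would turn it into the enantiomer.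

Step 3
Reactants: 3 (4R,6R)-4-hydroxy-2,2,6-trimethylcyclohexan-1-one
Product: 4 (4R,6R)-4-(tert-butyldimethylsilyloxy)-2,2,6-trimethylcyclohexan-1-one
Conditions: TBSCl, imidazole, DMF, rt
Reagents that add atoms: tert-butyldimethylsilyl chloride, CC(C)(C)[Si](C)(C)Cl
Why: Imidazole-promoted silylation of a secondary alcohol; the silyl ether should tolerate the amide base, the couplings, the hydride and the KOH used later.

Step 4
Reactants: 4 (4R,6R)-4-(tert-butyldimethylsilyloxy)-2,2,6-trimethylcyclohexan-1-one
Product: 5 (4R)-4-(tert-butyldimethylsilyloxy)-2,6,6-trimethylcyclohex-1-en-1-yl trifluoromethanesulfonate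
Conditions: LiN(i-Pr)2, THF, −78 °C; then PhNTf2, −78 °C → rt
Reagents that add atoms: N-phenylbis(trifluoromethanesulfonimide), O=S(=O)(N(c1ccccc1)S(=O)(=O)C(F)(F)F)C(F)(F)F
Why: Enolate formation and O-triflation; only C6 carries an α-hydrogen (C2 is quaternary), so a single tetrasubstituted enol triflate can form. The relay centre C6 disappears and the silyloxy-bearing centre, which is γ to the carbonyl and cannot be eliminated, is untouched.

Step 5
Reactants: 5 (4R)-4-(tert-butyldimethylsilyloxy)-2,6,6-trimethylcyclohex-1-en-1-yl trifluoromethanesulfonate; 6 (E)-3-methylpent-2-en-4-yn-1-ol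
Product: 7 C15 enynol (2E)-5-[(4R)-4-(tert-butyldimethylsilyloxy)-2,6,6-trimethylcyclohex-1-en-1-yl]-3-methylpent-2-en-4-yn-1-ol
Conditions: Pd(PPh3)4 (5 mol%), CuI (10 mol%), i-Pr2NH, DMF, rt → 50 °C, Ar
Reagents that add atoms: none
Why: Sonogashira coupling of a vinyl triflate with a terminal alkyne; oxidative addition of zerovalent palladium into the C–OTf bond is feasible despite the two flanking substituents, and the linear copper acetylide is a small coupling partner. The step forms C6–C7 and does not involve the 9E alkene of 6.

Step 6
Reactants: 7 C15 enynol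
Product: 8 C15 enynal (2E)-5-[(4R)-4-(tert-butyldimethylsilyloxy)-2,6,6-trimethylcyclohex-1-en-1-yl]-3-methylpent-2-en-4-ynal
Conditions: MnO2 (activated, excess), CH2Cl2, rt, dark
Reagents that add atoms: none
Why: Surface oxidation of an allylic alcohol on MnO2; the silyl ether, the alkyne and the ring alkene are inert and the neutral conditions should leave the 9E bond in place.

Step 7
Reactants: 8 C15 enynal; 9 ethyl (2E)-4-(diethoxyphosphoryl)-3-methylbut-2-enoate
Product: 10 C20 ester ethyl (2E,4E,6E)-9-[(4R)-4-(tert-butyldimethylsilyloxy)-2,6,6-trimethylcyclohex-1-en-1-yl]-3,7-dimethylnona-2,4,6-trien-8-ynoate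
Conditions: 9, LiN(SiMe3)2, THF, −78 °C; then 8, −78 → 0 °C, dark
Reagents that add atoms: none
Why: Horner–Wadsworth–Emmons olefination with a vinylogous phosphonate; attack of the allylic anion through its α-carbon and syn-elimination of phosphate give the E C11=C12 bond, and C13=C14 is carried in from 9. Any 13Z isomer arising from the delocalised anion is removed by chromatography at this stage.

Step 8
Reactants: 10 C20 ester
Product: 11 C20 alcohol (2E,4E,6E)-9-[(4R)-4-(tert-butyldimethylsilyloxy)-2,6,6-trimethylcyclohex-1-en-1-yl]-3,7-dimethylnona-2,4,6-trien-8-yn-1-ol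
Conditions: i-Bu2AlH (2.5 equiv), CH2Cl2, −78 °C; aq. KNaC4H4O6 work-up
Reagents that add atoms: none
Why: 1,2-Reduction of a conjugated ester to the allylic alcohol by an aluminium hydride; at −78 °C no conjugate reduction is expected and the silyl ether and alkyne are untouched.

Step 9
Reactants: 12 1,1-dimethoxypropan-2-one; 13 vinylmagnesium bromide
Product: 14 1,1-dimethoxy-2-methylbut-3-en-2-ol (racemic)
Conditions: CH2=CHMgBr, THF, −78 → 0 °C; aq. NH4Cl
Reagents that add atoms: none
Why: Grignard addition to a ketone; the acetal is inert to the reagent. The new tertiary centre is racemic and is removed in step 10.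

Step 10
Reactants: 14 1,1-dimethoxy-2-methylbut-3-en-2-ol
Product: 15 (2E)-4-bromo-1,1-dimethoxy-2-methylbut-2-ene
Conditions: PBr3 (0.4 equiv), pyridine (cat.), Et2O, −20 → 0 °C
Reagents that add atoms: phosphorus tribromide, BrP(Br)Br
Why: Bromination of a tertiary vinyl carbinol with allylic transposition (SN2'-type collapse of the bromophosphite, as in the conversion of tertiary terpene vinyl carbinols into primary allylic bromides); the larger acetal-bearing group should end trans to CH2Br. Pyridine buffers the HBr so that the acetal survives.

Step 11
Reactants: 15 (2E)-4-bromo-1,1-dimethoxy-2-methylbut-2-ene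
Product: 16 diethyl [(2E)-4,4-dimethoxy-3-methylbut-2-en-1-yl]phosphonate
Conditions: P(OEt)3 (neat), 120 °C, EtBr distilled off
Reagents that add atoms: triethyl phosphite, CCOP(OCC)OCC
Why: Michaelis–Arbuzov reaction of a primary allylic bromide; the conditions are neutral and leave the acetal intact.

Step 12
Reactants: 16 diethyl [(2E)-4,4-dimethoxy-3-methylbut-2-en-1-yl]phosphonate; 17 (E)-4-acetoxy-2-methylbut-2-enal
Product: 18 (2E,4E,6E)-8,8-dimethoxy-3,7-dimethylocta-2,4,6-trien-1-yl acetate
Conditions: 16, NaN(SiMe3)2, THF, −78 °C; then 17, −78 → 0 °C
Reagents that add atoms: none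
Why: Horner–Wadsworth–Emmons olefination forming the E C11'=C12' bond; the base is consumed by 16 before 17 is added, and addition to the aldehyde is faster than attack on the acetate. The E C13'=C14' bond of 17 is retained, and any Z geometry at C9'=C10' will correct itself at the enal stage in step 19.

Step 13
Reactants: 18 (2E,4E,6E)-8,8-dimethoxy-3,7-dimethylocta-2,4,6-trien-1-yl acetate
Product: 19 (2E,4E,6E)-8,8-dimethoxy-3,7-dimethylocta-2,4,6-trien-1-ol
Conditions: K2CO3 (0.2 equiv), MeOH, 0 °C → rt
Reagents that add atoms: none
Why: Base-catalysed methanolysis of the acetate (transesterification); the acetal is stable to base, and the product is purified on silica deactivated with Et3N.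

Step 14
Reactants: 19 (2E,4E,6E)-8,8-dimethoxy-3,7-dimethylocta-2,4,6-trien-1-ol
Product: 20 S-[(2E,4E,6E)-8,8-dimethoxy-3,7-dimethylocta-2,4,6-trien-1-yl] ethanethioate
Conditions: PPh3, DIAD, AcSH, THF, 0 °C, dark
Reagents that add atoms: thioacetic acid, CC(=O)S
Why: Mitsunobu reaction; thioacetate displaces the alkoxyphosphonium group at the primary carbon by SN2. The thioacid is taken up at once by the betaine, so the acetal is not exposed to free acid in this anhydrous medium.

Step 15
Reactants: 11 C20 alcohol
Product: 21 C20 allylic bromide tert-butyl({(1R)-4-[(3E,5E,7E)-9-bromo-3,7-dimethylnona-3,5,7-trien-1-yn-1-yl]-3,5,5-trimethylcyclohex-3-en-1-yl}oxy)dimethylsilane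
Conditions: PBr3 (0.4 equiv), pyridine (cat.), Et2O, −30 → −10 °C, dark; cold aq. NaHCO3 work-up; used at once
Reagents that add atoms: phosphorus tribromide, BrP(Br)Br
Why: Low-temperature bromination of a primary allylic alcohol through its bromophosphite (SN2), as used for polyene alcohols of this type. The bromide is not stored and goes directly into step 16.

Step 16
Reactants: 20 S-[(2E,4E,6E)-8,8-dimethoxy-3,7-dimethylocta-2,4,6-trien-1-yl] ethanethioate; 21 C20 allylic bromide
Product: 23 bis-allylic sulfide joining C15 and C15' (C3 silyl ether and C8' dimethyl acetal), via C10 thiol 22 (not isolated)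
Conditions: 20, K2CO3, MeOH (degassed), 0 °C; then 21 in THF, −20 → 0 °C, Ar, dark
Reagents that add atoms: none
Why: Methanolysis of the thioacetate releases the thiolate, which alkylates the primary allylic bromide by SN2 (thioether synthesis). The soft nucleophile should attack C15 directly and faster than methanol or any vinylogous pathway.

Step 17
Reactants: 23 bis-allylic sulfide
Product: 24 bis-allylic C15–SO2–C15' sulfone (C3 silyl ether and C8' dimethyl acetal)
Conditions: (n-Pr)4N[RuO4] (10 mol%), NMO (4 equiv), 4 Å MS, MeCN/CH2Cl2, rt, dark
Reagents that add atoms: N-methylmorpholine N-oxide, C[N+]1([O-])CCOCC1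
Why: Perruthenate-catalysed oxidation of a sulfide to the sulfone with an amine N-oxide as terminal oxidant; oxygen transfer to sulfur is much faster than any reaction at C=C. The medium is neutral and anhydrous, so the acetal and the silyl ether stay, and no free hydroxyl is present that could be oxidised.

Step 18
Reactants: 24 bis-allylic C15–SO2–C15' sulfone
Product: 28 all-E C3 silyl ether C8' dimethyl acetal of the target, via α-bromo sulfone 25 (not isolated), via episulfone 26 (not isolated), via 15Z isomer 27 (not isolated)
Conditions: KOH/Al2O3 (powdered, excess), CBr2F2 (5 equiv), t-BuOH/CH2Cl2, 0 °C → rt, dark; filter; then heptane, 80 °C, Ar, dark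
Reagents that add atoms: none
Why: KOH on Al2O3 removes a proton from C15 or C15', each acidified by the sulfonyl group and by its allylic position, and the carbanion takes bromine from CBr2F2 to give α-bromo sulfone 25 (the regioisomer brominated on the other side leads to the same alkene). A second deprotonation on the opposite α-carbon is followed by intramolecular displacement of bromide, a 3-exo-tet closure to the transient episulfone 26, which loses SO2 cheletropically and leaves the C15=C15' bond. This is the Ramberg–Bäcklund reaction in its one-flask form with in situ halogenation, a reaction type already applied to bis-allylic sulfones to make conjugated trienes. No permanent ring and no stereocentre is formed, and the transient centres of 25 and 26 vanish with the sulfur. The selectivity needed is geometric: the ring protons of 26 exchange under the basic conditions, so the episulfone settles to its trans form before extrusion and the E alkene should dominate. Whatever 15Z isomer 27 forms is converted in the heating stage, because rotation about the central bond of the polyene has the lowest barrier; iodine and light are avoided since they would also equilibrate C9=C10. Site selectivity rests on the sulfonyl group, which keeps the charge and therefore the bromination on the α-carbons and not on the vinylogous positions C13, C11, C13' or C11'. The silyl ether, the acetal and the alkyne are inert to KOH, and the difluorocarbene released from CBr2F2 is trapped by the alkoxide medium and is not expected to add to the polyene.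

Step 19
Reactants: 28 all-E C3 silyl ether C8' dimethyl acetal of the target
Product: 30 (3R)-3-hydroxy-7,8-didehydro-8'-apo-β-caroten-8'-al, via hydroxy acetal 29 (not isolated)
Conditions: Bu4NF, THF, 0 °C → rt; then 0.5 M aq. HCl to pH 2, THF/H2O, 0 °C → rt, dark
Reagents that add atoms: water, O
Why: Fluoride cleaves the Si–O bond while the acetal still protects the aldehyde, so the basic fluoride never meets the polyenal. Acidification then hydrolyses the conjugated dimethyl acetal, which ionises easily to a polyene-stabilised oxocarbenium ion, under conditions too mild to harm the chain and under which the α-methyl enal settles as E. The C3 centre takes no part.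

## Compound list

1 | ketoisophorone (2,6,6-trimethylcyclohex-2-ene-1,4-dione) | CC1=CC(=O)CC(C)(C)C1=O | starting material
2 | (6R)-2,2,6-trimethylcyclohexane-1,4-dione | C[C@@H]1CC(=O)CC(C)(C)C1=O | intermediate
3 | (4R,6R)-4-hydroxy-2,2,6-trimethylcyclohexan-1-one (hydroxyl trans to the 6-methyl group) | C[C@@H]1C[C@@H](O)CC(C)(C)C1=O | intermediate
4 | (4R,6R)-4-(tert-butyldimethylsilyloxy)-2,2,6-trimethylcyclohexan-1-one | C[C@@H]1C[C@@H](O[Si](C)(C)C(C)(C)C)CC(C)(C)C1=O | intermediate
5 | (4R)-4-(tert-butyldimethylsilyloxy)-2,6,6-trimethylcyclohex-1-en-1-yl trifluoromethanesulfonate | CC1=C(OS(=O)(=O)C(F)(F)F)C(C)(C)C[C@H](O[Si](C)(C)C(C)(C)C)C1 | intermediate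
6 | (E)-3-methylpent-2-en-4-yn-1-ol | C#C/C(C)=C/CO | starting material
7 | C15 enynol, (2E)-5-[(4R)-4-(tert-butyldimethylsilyloxy)-2,6,6-trimethylcyclohex-1-en-1-yl]-3-methylpent-2-en-4-yn-1-ol | CC1=C(C#C/C(C)=C/CO)C(C)(C)C[C@H](O[Si](C)(C)C(C)(C)C)C1 | intermediate
8 | C15 enynal, (2E)-5-[(4R)-4-(tert-butyldimethylsilyloxy)-2,6,6-trimethylcyclohex-1-en-1-yl]-3-methylpent-2-en-4-ynal | CC1=C(C#C/C(C)=C/C=O)C(C)(C)C[C@H](O[Si](C)(C)C(C)(C)C)C1 | intermediate
9 | ethyl (2E)-4-(diethoxyphosphoryl)-3-methylbut-2-enoate (triethyl 3-methyl-4-phosphonocrotonate) | CCOC(=O)/C=C(\C)CP(=O)(OCC)OCC | starting material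
10 | C20 ester, ethyl (2E,4E,6E)-9-[(4R)-4-(tert-butyldimethylsilyloxy)-2,6,6-trimethylcyclohex-1-en-1-yl]-3,7-dimethylnona-2,4,6-trien-8-ynoate | CC1=C(C#C/C(C)=C/C=C/C(C)=C/C(=O)OCC)C(C)(C)C[C@H](O[Si](C)(C)C(C)(C)C)C1 | intermediate
11 | C20 alcohol, (2E,4E,6E)-9-[(4R)-4-(tert-butyldimethylsilyloxy)-2,6,6-trimethylcyclohex-1-en-1-yl]-3,7-dimethylnona-2,4,6-trien-8-yn-1-ol | CC1=C(C#C/C(C)=C/C=C/C(C)=C/CO)C(C)(C)C[C@H](O[Si](C)(C)C(C)(C)C)C1 | intermediate
12 | 1,1-dimethoxypropan-2-one (pyruvaldehyde dimethyl acetal) | CC(=O)C(OC)OC | starting material
13 | vinylmagnesium bromide | C=C[Mg]Br | starting material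
14 | 1,1-dimethoxy-2-methylbut-3-en-2-ol (racemic) | C=CC(C)(O)C(OC)OC | intermediate
15 | (2E)-4-bromo-1,1-dimethoxy-2-methylbut-2-ene | BrC/C=C(\C)C(OC)OC | intermediate
16 | diethyl [(2E)-4,4-dimethoxy-3-methylbut-2-en-1-yl]phosphonate | CCOP(=O)(OCC)C/C=C(\C)C(OC)OC | intermediate
17 | (E)-4-acetoxy-2-methylbut-2-enal | CC(=O)OC/C=C(\C)C=O | starting material
18 | (2E,4E,6E)-8,8-dimethoxy-3,7-dimethylocta-2,4,6-trien-1-yl acetate | CC(=O)OC/C=C(C)/C=C/C=C(\C)C(OC)OC | intermediate
19 | (2E,4E,6E)-8,8-dimethoxy-3,7-dimethylocta-2,4,6-trien-1-ol | OC/C=C(C)/C=C/C=C(\C)C(OC)OC | intermediate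
20 | S-[(2E,4E,6E)-8,8-dimethoxy-3,7-dimethylocta-2,4,6-trien-1-yl] ethanethioate | CC(=O)SC/C=C(C)/C=C/C=C(\C)C(OC)OC | intermediate
21 | C20 allylic bromide, tert-butyl({(1R)-4-[(3E,5E,7E)-9-bromo-3,7-dimethylnona-3,5,7-trien-1-yn-1-yl]-3,5,5-trimethylcyclohex-3-en-1-yl}oxy)dimethylsilane | CC1=C(C#C/C(C)=C/C=C/C(C)=C/CBr)C(C)(C)C[C@H](O[Si](C)(C)C(C)(C)C)C1 | intermediate
22 | C10 thiol, (2E,4E,6E)-8,8-dimethoxy-3,7-dimethylocta-2,4,6-triene-1-thiol (formed in the flask in step 16) | SC/C=C(C)/C=C/C=C(\C)C(OC)OC | intermediate
23 | bis-allylic sulfide with sulfur between C15 and C15' (3R, C3 tert-butyldimethylsilyl ether, C8' dimethyl acetal) | CC1=C(C#C/C(C)=C/C=C/C(C)=C/CSC/C=C(C)/C=C/C=C(\C)C(OC)OC)C(C)(C)C[C@H](O[Si](C)(C)C(C)(C)C)C1 | intermediate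
24 | bis-allylic C15–SO2–C15' sulfone (3R, C3 tert-butyldimethylsilyl ether, C8' dimethyl acetal) | CC1=C(C#C/C(C)=C/C=C/C(C)=C/CS(=O)(=O)C/C=C(C)/C=C/C=C(\C)C(OC)OC)C(C)(C)C[C@H](O[Si](C)(C)C(C)(C)C)C1 | intermediate
25 | α-bromo sulfone, drawn with bromine on C15 (new centre uncontrolled; formed in the flask in step 18) | CC1=C(C#C/C(C)=C/C=C/C(C)=C/C(Br)S(=O)(=O)C/C=C(C)/C=C/C=C(\C)C(OC)OC)C(C)(C)C[C@H](O[Si](C)(C)C(C)(C)C)C1 | intermediate
26 | episulfone, 2,3-disubstituted thiirane 1,1-dioxide spanning C15 and C15' (trans expected, ring centres not defined; formed in the flask in step 18) | CC1=C(C#C/C(C)=C/C=C/C(C)=C/C2C(/C=C(C)/C=C/C=C(\C)C(OC)OC)S2(=O)=O)C(C)(C)C[C@H](O[Si](C)(C)C(C)(C)C)C1 | intermediate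
27 | 15Z isomer of 28 (minor; formed in the flask in step 18 and isomerised on heating) | CC1=C(C#C/C(C)=C/C=C/C(C)=C/C=C\C=C(C)\C=C\C=C(/C)C(OC)OC)C(C)(C)C[C@H](O[Si](C)(C)C(C)(C)C)C1 | intermediate
28 | all-E (3R)-3-(tert-butyldimethylsilyloxy)-7,8-didehydro-8'-apo-β-caroten-8'-al dimethyl acetal | CC1=C(C#C/C(C)=C/C=C/C(C)=C/C=C/C=C(C)/C=C/C=C(\C)C(OC)OC)C(C)(C)C[C@H](O[Si](C)(C)C(C)(C)C)C1 | intermediate
29 | all-E (3R)-3-hydroxy-7,8-didehydro-8'-apo-β-caroten-8'-al dimethyl acetal (formed in the flask in step 19) | CC1=C(C#C/C(C)=C/C=C/C(C)=C/C=C/C=C(C)/C=C/C=C(\C)C(OC)OC)C(C)(C)C[C@H](O)C1 | intermediate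
30 | (3R)-3-hydroxy-7,8-didehydro-8'-apo-β-caroten-8'-al, (2E,4E,6E,8E,10E,12E,14E)-17-[(4R)-4-hydroxy-2,6,6-trimethylcyclohex-1-en-1-yl]-2,6,11,15-tetramethylheptadeca-2,4,6,8,10,12,14-heptaen-16-ynal | CC1=C(C#C/C(C)=C/C=C/C(C)=C/C=C/C=C(C)/C=C/C=C(\C)C=O)C(C)(C)C[C@H](O)C1 | target

## Step count and least certain steps

Total step count: 19. Longest linear sequence: 13 steps (steps 1–8 and 15–19, from 1). The C10 branch (steps 9–14) joins at step 16.

**Step 18 (key step).** Three processes are most likely to go wrong.
- Reaction through the delocalised carbanions at positions other than C15 and C15': bromination or 1,3-elimination at vinylogous carbons, or base-induced migration of the C13=C14 or C13'=C14' bonds into conjugation with the sulfone before halogenation occurs.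
- Partial loss of geometry at the trisubstituted alkenes next to the sulfone, because the carbanions are polyenyl anions with lowered rotation barriers.
- Incomplete E selectivity in the extrusion, and slow equilibration of C9=C10 if the heating stage is prolonged.

Fallback: keep the C15=C15' disconnection but form the bond by a Wittig reaction, setting out from bromide 21 and alcohol 19. Compound 21 with PPh3 in CH2Cl2 at 0 °C would give the C20 triphenylphosphonium bromide F1. Compound 19 with MnO2 in CH2Cl2 would give the C10 acetal aldehyde F2. The ylide of F1 (NaOMe, MeOH/CH2Cl2, 0 °C) and F2 would give the C15=C15' alkene as an E/Z mixture, which is heated in heptane as in step 18. The route is rejoined at 28.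

**Step 15 (with its use in step 16).** The bromide of a pentaene-yne system ionises very easily. Solvolysis, elimination to rearranged hydrocarbons and return of bromide at vinylogous positions can all overtake the bimolecular reaction with the thiolate, and the acid released can begin to cleave the silyl ether.

Fallback: reverse the polarity of the S-alkylation so that no C20 halide is needed, setting out from 11 and 19. A Mitsunobu reaction of 11 (PPh3, DIAD, AcSH, THF, 0 °C) would give the C20 thioacetate F3. Compound 19 with MsCl, LiCl and s-collidine in DMF at 0 °C would give the C10 allylic chloride F4, which is less prone to ionise because its triene ends in the σ-withdrawing acetal. K2CO3 in MeOH would release the C20 thiol F5, which is alkylated in the same flask by F4. The route is rejoined at sulfide 23.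

**Step 17.** Oxygen transfer to the electron-rich polyene (epoxidation or cleavage) may compete with the second oxidation at sulfur. The reaction may also stall at the allylic sulfoxide, which can leak away by Mislow–Evans [2,3] rearrangement to a sulfenate.

Fallback: make the sulfone by S-alkylation of a sulfinate, so that the assembled polyene is never exposed to an oxidant, setting out from 21 and 18. Compound 21 would alkylate sodium 3-methoxy-3-oxopropane-1-sulfinate (DMSO, rt) to give the C20 sulfonylpropanoate F6. NaOMe in MeOH/THF would induce retro-Michael loss of methyl acrylate and leave the sodium C20 sulfinate F7. F7 and allylic acetate 18 with Pd(PPh3)4 (cat.) in THF (allylic substitution of the Tsuji–Trost type, with sulfur attacking the unhindered terminus C15') would give sulfone 24 directly, where the route is rejoined.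

**Step 10.** HBr may cleave the acetal, and direct substitution at the tertiary carbon or poor E/Z control in the allylic transposition would lower the quality of 15.

Fallback: build the allylic bromide with the oxygen already on the primary carbon, setting out from 12. A Horner–Wadsworth–Emmons reaction of 12 with triethyl phosphonoacetate (NaH, THF, 0 °C → rt) would give the ester F8, with the E isomer separated. Reduction with i-Bu2AlH (CH2Cl2, −78 °C) would give the allylic alcohol F9. An Appel reaction (CBr4, PPh3, CH2Cl2, 0 °C) under neutral conditions would give 15, where the route is rejoined.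

## Further compounds

F1 | step 18 | C20 triphenylphosphonium bromide, {(2E,4E,6E)-9-[(4R)-4-(tert-butyldimethylsilyloxy)-2,6,6-trimethylcyclohex-1-en-1-yl]-3,7-dimethylnona-2,4,6-trien-8-yn-1-yl}triphenylphosphonium bromide | CC1=C(C#C/C(C)=C/C=C/C(C)=C/C[P+](c2ccccc2)(c2ccccc2)c2ccccc2)C(C)(C)C[C@H](O[Si](C)(C)C(C)(C)C)C1.[Br-]
F2 | step 18 | C10 acetal aldehyde, (2E,4E,6E)-8,8-dimethoxy-3,7-dimethylocta-2,4,6-trienal | O=C/C=C(C)/C=C/C=C(\C)C(OC)OC
F3 | step 15 | C20 thioacetate, S-{(2E,4E,6E)-9-[(4R)-4-(tert-butyldimethylsilyloxy)-2,6,6-trimethylcyclohex-1-en-1-yl]-3,7-dimethylnona-2,4,6-trien-8-yn-1-yl} ethanethioate | CC1=C(C#C/C(C)=C/C=C/C(C)=C/CSC(C)=O)C(C)(C)C[C@H](O[Si](C)(C)C(C)(C)C)C1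
F4 | step 15 | C10 allylic chloride, (2E,4E,6E)-8-chloro-1,1-dimethoxy-2,6-dimethylocta-2,4,6-triene | ClC/C=C(C)/C=C/C=C(\C)C(OC)OC
F5 | step 15 | C20 thiol, (2E,4E,6E)-9-[(4R)-4-(tert-butyldimethylsilyloxy)-2,6,6-trimethylcyclohex-1-en-1-yl]-3,7-dimethylnona-2,4,6-trien-8-yne-1-thiol | CC1=C(C#C/C(C)=C/C=C/C(C)=C/CS)C(C)(C)C[C@H](O[Si](C)(C)C(C)(C)C)C1
F6 | step 17 | C20 sulfonylpropanoate, methyl 3-({(2E,4E,6E)-9-[(4R)-4-(tert-butyldimethylsilyloxy)-2,6,6-trimethylcyclohex-1-en-1-yl]-3,7-dimethylnona-2,4,6-trien-8-yn-1-yl}sulfonyl)propanoate | CC1=C(C#C/C(C)=C/C=C/C(C)=C/CS(=O)(=O)CCC(=O)OC)C(C)(C)C[C@H](O[Si](C)(C)C(C)(C)C)C1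
F7 | step 17 | sodium C20 sulfinate, sodium (2E,4E,6E)-9-[(4R)-4-(tert-butyldimethylsilyloxy)-2,6,6-trimethylcyclohex-1-en-1-yl]-3,7-dimethylnona-2,4,6-trien-8-yne-1-sulfinate | CC1=C(C#C/C(C)=C/C=C/C(C)=C/CS(=O)[O-])C(C)(C)C[C@H](O[Si](C)(C)C(C)(C)C)C1.[Na+]
F8 | step 10 | ethyl (2E)-4,4-dimethoxy-3-methylbut-2-enoate | CCOC(=O)/C=C(\C)C(OC)OC
F9 | step 10 | (2E)-4,4-dimethoxy-3-methylbut-2-en-1-ol | OC/C=C(\C)C(OC)OC
A1 | alternative 1 | acyclic tertiary alcohol, (4R,6E)-4-(tert-butyldiphenylsilyloxy)-2,6-dimethyl-9-(trimethylsilyl)non-6-en-8-yn-2-ol | CC(C)(O)C[C@H](O[Si](c1ccccc1)(c1ccccc1)C(C)(C)C)C/C(C)=C/C#C[Si](C)(C)C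
A2 | alternative 1 | ring enyne, tert-butyl({(1R)-3,5,5-trimethyl-4-[(trimethylsilyl)ethynyl]cyclohex-3-en-1-yl}oxy)diphenylsilane | CC1=C(C#C[Si](C)(C)C)C(C)(C)C[C@H](O[Si](c2ccccc2)(c2ccccc2)C(C)(C)C)C1
A3 | alternative 2 | ring 1,3-diyne, {[(1R)-4-(buta-1,3-diyn-1-yl)-3,5,5-trimethylcyclohex-3-en-1-yl]oxy}(tert-butyl)dimethylsilane | CC1=C(C#CC#C)C(C)(C)C[C@H](O[Si](C)(C)C(C)(C)C)C1
A4 | alternative 2 | hexaenyl iodide, tert-butyl{[(2E,4E,6E,8E,10E,12E)-13-iodo-2,6,11-trimethyltrideca-2,4,6,8,10,12-hexaen-1-yl]oxy}dimethylsilane | I/C=C/C(C)=C/C=C/C=C(C)/C=C/C=C(\C)CO[Si](C)(C)C(C)(C)C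
A5 | alternative 2 | bis-silyl ether of the C8' alcohol corresponding to the target | CC1=C(C#C/C(C)=C/C=C/C(C)=C/C=C/C=C(C)/C=C/C=C(\C)CO[Si](C)(C)C(C)(C)C)C(C)(C)C[C@H](O[Si](C)(C)C(C)(C)C)C1
A6 | alternative 3 | ring sulfone, tert-butyldimethyl({(1R)-3,5,5-trimethyl-4-[(phenylsulfonyl)methyl]cyclohex-3-en-1-yl}oxy)silane | CC1=C(CS(=O)(=O)c2ccccc2)C(C)(C)C[C@H](O[Si](C)(C)C(C)(C)C)C1
A7 | alternative 3 | symmetrical C20 dialdehyde, (2E,4E,6E,8E,10E,12E,14E)-2,6,11,15-tetramethylhexadeca-2,4,6,8,10,12,14-heptaenedial | O=C/C(C)=C/C=C/C(C)=C/C=C/C=C(C)/C=C/C=C(\C)C=O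
A8 | alternative 3 | mono-dimethyl acetal of the symmetrical C20 dialdehyde, (2E,4E,6E,8E,10E,12E,14E)-16,16-dimethoxy-2,6,11,15-tetramethylhexadeca-2,4,6,8,10,12,14-heptaenal | O=C/C(C)=C/C=C/C(C)=C/C=C/C=C(C)/C=C/C=C(\C)C(OC)OC
A9 | alternative 3 | C3 tert-butyldimethylsilyl ether C8' dimethyl acetal of the target (identical with 28) | CC1=C(C#C/C(C)=C/C=C/C(C)=C/C=C/C=C(C)/C=C/C=C(\C)C(OC)OC)C(C)(C)C[C@H](O[Si](C)(C)C(C)(C)C)C1
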